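**Retrosynthetic overview**

1. Aristophenone A is taken back to its bis(methoxymethyl) ether; only the catechol is masked.
2. Both rings of the bicyclo[3.3.1]nonane are opened together by cutting C5–C6, C5–C9 and C2–C3. This gives an aryl 1,3-diketone (C3, C4, C5, the C5 prenyl, the aroyl group) and an acyclic iodo malonate (C6, C7, C8, C1, with C2 and C9 as the two ester carbons).
3. Forward, in one flask: C5 alkylation, then ring B (C5 to C9), then ring A (C3 to C2).
4. The iodo malonate comes from an Evans imide: C7 is set by auxiliary-controlled prenylation, and the C8–C1 quaternary pair by conjugate addition to an isopropylidene malonate followed by C1 prenylation.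
5. The aryl diketone comes from a crossed Claisen condensation of 6-methylhept-5-en-2-one with a protected protocatechuate ester; C1 and C5 are set by C7 during the ring closures.

Assumption: the target is treated as the drawn 4-hydroxy enol tautomer, (1S,5S,7R), with core atoms C1–C9 numbered as in that name (C1 is the bridgehead next to CMe2 C8, C5 the bridgehead next to CH2 C6).

**Route**

Step 1
Reactants: 1 methyl 3,4-dihydroxybenzoate
Product: 2 methyl 3,4-bis(methoxymethoxy)benzoate
Conditions: MOMCl, i-Pr2NEt, CH2Cl2, 0 → 23 °C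
Reagents that add atoms: chloromethyl methyl ether, COCCl
Why: O-alkylation of both phenols (MOM protection) masks the catechol for the strongly basic steps that follow and creates no stereocentre.

Step 2
Reactants: 2 methyl 3,4-bis(methoxymethoxy)benzoate; 3 6-methylhept-5-en-2-one
Product: 4 1-[3,4-bis(methoxymethoxy)phenyl]-7-methyloct-6-ene-1,3-dione
Conditions: NaH, THF, 0 → 65 °C; AcOH
Reagents that add atoms: none
Why: Crossed Claisen condensation in which the methyl ketone is acylated at its CH3 terminus (the less substituted, thermodynamically favoured β-diketonate), giving the unit that carries C3, C4, C5, the C5 prenyl group and the aroyl group without any stereocentre.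

Step 3
Reactants: 5 (4S)-3-acetyl-4-benzyl-1,3-oxazolidin-2-one; 6 diethyl 2-(propan-2-ylidene)propanedioate
Product: 7 diethyl 2-{4-[(4S)-4-benzyl-2-oxo-1,3-oxazolidin-3-yl]-2-methyl-4-oxobutan-2-yl}propanedioate
Conditions: TiCl4 (2.1 equiv), i-Pr2NEt (1.1 equiv), CH2Cl2, −78 → 0 °C
Reagents that add atoms: none
Why: Evans-type titanium-enolate Michael addition in which the unhindered chlorotitanium acetate enolate of 5 adds to the TiCl4-chelated alkylidene malonate at its β,β-dimethyl carbon, making the C7–C8 bond beside the quaternary C8 that already carries C1 and creating no stereocentre.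

Step 4
Reactants: 7 diethyl 2-{4-[(4S)-4-benzyl-2-oxo-1,3-oxazolidin-3-yl]-2-methyl-4-oxobutan-2-yl}propanedioate; 8 1-bromo-3-methylbut-2-ene (prenyl bromide)
Product: 10 diethyl 2-{(3S)-3-[(4S)-4-benzyl-2-oxo-1,3-oxazolidine-3-carbonyl]-2,6-dimethylhept-5-en-2-yl}-2-(3-methylbut-2-en-1-yl)propanedioate, via mono-prenyl imide 9 (not isolated)
Conditions: NaN(SiMe3)2 (2.1 equiv), THF, −78 °C; 8 (3 equiv), −78 → 23 °C
Reagents that add atoms: none
Why: Evans asymmetric alkylation followed by malonate alkylation, in which the malonate C–H is removed first (so the imide enolate cannot expel a malonate anion by retro-Michael cleavage), the chelated Z sodium imide enolate is prenylated at −78 °C on the face opposite the benzyl group to set C7 (3S here, 7R in the target, dr expected ≥ 95:5), and the sodium malonate is prenylated on warming to complete quaternary C1.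

Step 5
Reactants: 10 diethyl 2-{(3S)-3-[(4S)-4-benzyl-2-oxo-1,3-oxazolidine-3-carbonyl]-2,6-dimethylhept-5-en-2-yl}-2-(3-methylbut-2-en-1-yl)propanedioate
Product: 11 diethyl 2-[(3S)-3-(hydroxymethyl)-2,6-dimethylhept-5-en-2-yl]-2-(3-methylbut-2-en-1-yl)propanedioate
Conditions: LiBH4, THF, 0 °C
Reagents that add atoms: none
Why: Reductive cleavage of the Evans imide, in which LiBH4 attacks the activated exocyclic imide carbonyl much faster than the two hindered ethyl esters, so C6 becomes CH2OH, the auxiliary is released and C7 is not touched.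

Step 6
Reactants: 11 diethyl 2-[(3S)-3-(hydroxymethyl)-2,6-dimethylhept-5-en-2-yl]-2-(3-methylbut-2-en-1-yl)propanedioate
Product: 12 diethyl 2-[(3S)-3-(iodomethyl)-2,6-dimethylhept-5-en-2-yl]-2-(3-methylbut-2-en-1-yl)propanedioate
Conditions: PPh3, I2, imidazole, CH2Cl2, 0 → 23 °C
Reagents that add atoms: iodine, II
Why: Appel-type iodination with pre-formed Ph3P–I2 converts the primary alcohol into the iodide under neutral conditions that spare the trisubstituted alkenes and C7, and the alcohol is used at once so that it does not lactonise onto a neighbouring ester.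

Step 7
Reactants: 4 1-[3,4-bis(methoxymethoxy)phenyl]-7-methyloct-6-ene-1,3-dione; 12 diethyl 2-[(3S)-3-(iodomethyl)-2,6-dimethylhept-5-en-2-yl]-2-(3-methylbut-2-en-1-yl)propanedioate
Product: 15 (1S,5S,7R)-3-[3,4-bis(methoxymethoxy)benzoyl]-4-hydroxy-8,8-dimethyl-1,5,7-tris(3-methylbut-2-en-1-yl)bicyclo[3.3.1]non-3-ene-2,9-dione, via open-chain diketo diester 13 (not isolated), via ring-B keto ester 14 (not isolated)
Conditions: LiN(i-Pr)2 (2.2 equiv), THF, −78 → 0 °C; 12, DMPU, −78 → 23 °C; LiN(i-Pr)2 (1.5 equiv), −78 → 45 °C; AcOH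
Reagents that add atoms: none
Why: Proposed new method: the dilithium dianion of 4 is alkylated at its γ-carbon C5 by the primary iodide (Hauser–Harris dianion alkylation), a second γ-deprotonation lets C5 attack one of the two identical esters on C1 (ring B, helped by the gem-dialkyl effect) and the β-diketonate carbon C3 then attacks the remaining ester (ring A) with the stabilised triketonate as the sink; because the first closure is reversible by retro-Dieckmann cleavage and ring A can only close from the chair in which the C2 ester and the C4 acyl group are both axial while the C7 prenyl group is equatorial, C1 and C5 are set by C7 as the exo (1S,5S) isomer, the endo alternative needing a 1,3-diaxial prenyl/acyl/ester triad; the closest known reaction type is the domino Dieckmann cyclisation of acyclic keto diesters to bicyclo[3.3.1]nonane-2,4,9-triones.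

Step 8
Reactants: 15 (1S,5S,7R)-3-[3,4-bis(methoxymethoxy)benzoyl]-4-hydroxy-8,8-dimethyl-1,5,7-tris(3-methylbut-2-en-1-yl)bicyclo[3.3.1]non-3-ene-2,9-dione
Product: 16 aristophenone A [(1S,5S,7R)-3-(3,4-dihydroxybenzoyl)-4-hydroxy-8,8-dimethyl-1,5,7-tris(3-methylbut-2-en-1-yl)bicyclo[3.3.1]non-3-ene-2,9-dione]
Conditions: HCl (2 M in MeOH), 0 → 23 °C
Reagents that add atoms: none
Why: Acid-catalysed acetal exchange with methanol (MOM cleavage) frees the catechol under conditions mild enough to leave the three prenyl groups and the enolised triketone intact, and no stereocentre is affected.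

**Compound list**

1 | methyl 3,4-dihydroxybenzoate | COC(=O)c1ccc(O)c(O)c1 | starting material
2 | methyl 3,4-bis(methoxymethoxy)benzoate | COCOc1ccc(cc1OCOC)C(=O)OC | intermediate
3 | 6-methylhept-5-en-2-one | CC(=O)CCC=C(C)C | starting material
4 | 1-[3,4-bis(methoxymethoxy)phenyl]-7-methyloct-6-ene-1,3-dione | COCOc1ccc(cc1OCOC)C(=O)CC(=O)CCC=C(C)C | intermediate
5 | (4S)-3-acetyl-4-benzyl-1,3-oxazolidin-2-one | CC(=O)N1[C@@H](Cc2ccccc2)COC1=O | starting material
6 | diethyl 2-(propan-2-ylidene)propanedioate | CCOC(=O)C(=C(C)C)C(=O)OCC | starting material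
7 | diethyl 2-{4-[(4S)-4-benzyl-2-oxo-1,3-oxazolidin-3-yl]-2-methyl-4-oxobutan-2-yl}propanedioate | CCOC(=O)C(C(=O)OCC)C(C)(C)CC(=O)N1[C@@H](Cc2ccccc2)COC1=O | intermediate
8 | 1-bromo-3-methylbut-2-ene | CC(C)=CCBr | starting material
9 | diethyl 2-{(3S)-3-[(4S)-4-benzyl-2-oxo-1,3-oxazolidine-3-carbonyl]-2,6-dimethylhept-5-en-2-yl}propanedioate (not isolated) | CCOC(=O)C(C(=O)OCC)C(C)(C)[C@H](CC=C(C)C)C(=O)N1[C@@H](Cc2ccccc2)COC1=O | intermediate
10 | diethyl 2-{(3S)-3-[(4S)-4-benzyl-2-oxo-1,3-oxazolidine-3-carbonyl]-2,6-dimethylhept-5-en-2-yl}-2-(3-methylbut-2-en-1-yl)propanedioate | CCOC(=O)C(CC=C(C)C)(C(=O)OCC)C(C)(C)[C@H](CC=C(C)C)C(=O)N1[C@@H](Cc2ccccc2)COC1=O | intermediate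
11 | diethyl 2-[(3S)-3-(hydroxymethyl)-2,6-dimethylhept-5-en-2-yl]-2-(3-methylbut-2-en-1-yl)propanedioate | CCOC(=O)C(CC=C(C)C)(C(=O)OCC)C(C)(C)[C@H](CC=C(C)C)CO | intermediate
12 | diethyl 2-[(3S)-3-(iodomethyl)-2,6-dimethylhept-5-en-2-yl]-2-(3-methylbut-2-en-1-yl)propanedioate | CCOC(=O)C(CC=C(C)C)(C(=O)OCC)C(C)(C)[C@H](CC=C(C)C)CI | intermediate
13 | diethyl 2-{(3R,5RS)-8-[3,4-bis(methoxymethoxy)phenyl]-2-methyl-3,5-bis(3-methylbut-2-en-1-yl)-6,8-dioxooctan-2-yl}-2-(3-methylbut-2-en-1-yl)propanedioate (not isolated) | CCOC(=O)C(CC=C(C)C)(C(=O)OCC)C(C)(C)[C@H](CC=C(C)C)CC(CC=C(C)C)C(=O)CC(=O)c1ccc(OCOC)c(OCOC)c1 | intermediate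
14 | ethyl (1S,3S,5R)-3-{3-[3,4-bis(methoxymethoxy)phenyl]-3-oxopropanoyl}-6,6-dimethyl-1,3,5-tris(3-methylbut-2-en-1-yl)-2-oxocyclohexane-1-carboxylate (not isolated) | CC(C)=CC[C@@H]1C[C@@](CC=C(C)C)(C(=O)CC(=O)c2ccc(OCOC)c(OCOC)c2)C(=O)[C@@](CC=C(C)C)(C(=O)OCC)C1(C)C | intermediate
15 | (1S,5S,7R)-3-[3,4-bis(methoxymethoxy)benzoyl]-4-hydroxy-8,8-dimethyl-1,5,7-tris(3-methylbut-2-en-1-yl)bicyclo[3.3.1]non-3-ene-2,9-dione | CC(C)=CC[C@@H]1C[C@]2(CC=C(C)C)C(=O)[C@@](CC=C(C)C)(C(=O)C(C(=O)c3ccc(OCOC)c(OCOC)c3)=C2O)C1(C)C | intermediate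
16 | aristophenone A, (1S,5S,7R)-3-(3,4-dihydroxybenzoyl)-4-hydroxy-8,8-dimethyl-1,5,7-tris(3-methylbut-2-en-1-yl)bicyclo[3.3.1]non-3-ene-2,9-dione | CC(C)=CC[C@@H]1C[C@]2(CC=C(C)C)C(=O)[C@@](CC=C(C)C)(C(=O)C(C(=O)c3ccc(O)c(O)c3)=C2O)C1(C)C | target

**Step count**

Total step count: 8.
Longest linear sequence: 6 (steps 3 to 8); steps 1 and 2 make the second fragment, which joins at step 7.

**Steps most likely to fail, with fallbacks**

Step 7 is the most likely to fail, because the tertiary C5 carbanion has to add to a hindered ester on C1 and the hindered iodide has to be displaced intermolecularly. The fallback inverts the order of bond formation: the acylation is done on the still secondary carbanion and ring B is closed by alkylation. It sets out from 11 and uses 4. Catalytic NaOEt in EtOH closes the δ-lactone ethyl (5S)-4,4-dimethyl-3,5-bis(3-methylbut-2-en-1-yl)-2-oxooxane-3-carboxylate F6. The dilithium dianion of 4 opens F6 at the more electrophilic lactone carbonyl and gives ethyl 7-[3,4-bis(methoxymethoxy)phenyl]-2-[(3S)-3-(hydroxymethyl)-2,6-dimethylhept-5-en-2-yl]-2,4-bis(3-methylbut-2-en-1-yl)-3,5,7-trioxoheptanoate F7. PPh3, I2 and imidazole give ethyl 7-[3,4-bis(methoxymethoxy)phenyl]-2-[(3S)-3-(iodomethyl)-2,6-dimethylhept-5-en-2-yl]-2,4-bis(3-methylbut-2-en-1-yl)-3,5,7-trioxoheptanoate F8. Cs2CO3 in MeCN closes ring B by intramolecular C-alkylation at C5 to give 14 as a mixture of ring diastereomers, and KOt-Bu in THF equilibrates these through retro-Dieckmann opening and closes ring A. The fallback comes back to the route at 15.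

Step 3 is the second risk, because the titanium enolate may not add to a β,β-disubstituted acceptor. The fallback makes the C7–C8 bond with an allyl nucleophile and reveals the C6 carbonyl by oxidative cleavage before any prenyl group is present. It sets out from 6. CH2=CHCH2MgCl in THF at −20 °C adds in conjugate fashion to give diethyl 2-(2-methylpent-4-en-2-yl)propanedioate F1. Ozonolysis (O3, CH2Cl2, −78 °C, then Me2S) gives diethyl 2-(2-methyl-4-oxobutan-2-yl)propanedioate F2. Oxidation with NaClO2 and NaH2PO4 in the presence of 2-methylbut-2-ene gives 5-ethoxy-4-(ethoxycarbonyl)-3,3-dimethyl-5-oxopentanoic acid F3. Pivaloyl chloride and Et3N give 2,2-dimethylpropanoic 5-ethoxy-4-(ethoxycarbonyl)-3,3-dimethyl-5-oxopentanoic anhydride F4, which acylates (4S)-4-benzyl-1,3-oxazolidin-2-one in the presence of LiCl and Et3N. The fallback comes back to the route at 7.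

Step 4 is the third risk, because the C7 enolate is of the neopentyl type and prenyl bromide may react slowly or in the SN2′ sense. The fallback brings in both groups as the smaller allyl group and converts them afterwards by olefin cross-metathesis. It sets out from 7. NaN(SiMe3)2 (2.1 equiv) and allyl iodide, in the same order of events as in step 4, give diethyl 2-{(3S)-3-[(4S)-4-benzyl-2-oxo-1,3-oxazolidine-3-carbonyl]-2-methylhex-5-en-2-yl}-2-(prop-2-en-1-yl)propanedioate F5. Cross-metathesis with excess 2-methylbut-2-ene and the second-generation Grubbs catalyst, (H2IMes)(PCy3)Cl2Ru=CHPh, in CH2Cl2 at 40 °C turns both allyl groups into prenyl groups. The fallback comes back to the route at 10.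

**Further compounds**

F1 | step 3 | diethyl 2-(2-methylpent-4-en-2-yl)propanedioate | CCOC(=O)C(C(=O)OCC)C(C)(C)CC=C
F2 | step 3 | diethyl 2-(2-methyl-4-oxobutan-2-yl)propanedioate | CCOC(=O)C(C(=O)OCC)C(C)(C)CC=O
F3 | step 3 | 5-ethoxy-4-(ethoxycarbonyl)-3,3-dimethyl-5-oxopentanoic acid | CCOC(=O)C(C(=O)OCC)C(C)(C)CC(=O)O
F4 | step 3 | 2,2-dimethylpropanoic 5-ethoxy-4-(ethoxycarbonyl)-3,3-dimethyl-5-oxopentanoic anhydride | CCOC(=O)C(C(=O)OCC)C(C)(C)CC(=O)OC(=O)C(C)(C)C
F5 | step 4 | diethyl 2-{(3S)-3-[(4S)-4-benzyl-2-oxo-1,3-oxazolidine-3-carbonyl]-2-methylhex-5-en-2-yl}-2-(prop-2-en-1-yl)propanedioate | C=CCC(C(=O)OCC)(C(=O)OCC)C(C)(C)[C@H](CC=C)C(=O)N1[C@@H](Cc2ccccc2)COC1=O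
F6 | step 7 | ethyl (5S)-4,4-dimethyl-3,5-bis(3-methylbut-2-en-1-yl)-2-oxooxane-3-carboxylate | CCOC(=O)C1(CC=C(C)C)C(=O)OC[C@@H](CC=C(C)C)C1(C)C
F7 | step 7 | ethyl 7-[3,4-bis(methoxymethoxy)phenyl]-2-[(3S)-3-(hydroxymethyl)-2,6-dimethylhept-5-en-2-yl]-2,4-bis(3-methylbut-2-en-1-yl)-3,5,7-trioxoheptanoate | CCOC(=O)C(CC=C(C)C)(C(=O)C(CC=C(C)C)C(=O)CC(=O)c1ccc(OCOC)c(OCOC)c1)C(C)(C)[C@H](CC=C(C)C)CO
F8 | step 7 | ethyl 7-[3,4-bis(methoxymethoxy)phenyl]-2-[(3S)-3-(iodomethyl)-2,6-dimethylhept-5-en-2-yl]-2,4-bis(3-methylbut-2-en-1-yl)-3,5,7-trioxoheptanoate | CCOC(=O)C(CC=C(C)C)(C(=O)C(CC=C(C)C)C(=O)CC(=O)c1ccc(OCOC)c(OCOC)c1)C(C)(C)[C@H](CC=C(C)C)CI
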